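**Retrosynthetic overview**
1. Target 21 ⇒ triol enone 18 + angelic acid 19: the ester C–O bond is made last, on the only secondary hydroxyl.
2. 18 ⇒ isopropylidene ketone 16: the C11–O bond comes from a Schenck ene oxygenation that also moves the alkene to C6=C7; 16 ⇒ ketone 12 + acetone (aldol addition, dehydration).
3. 12 ⇒ enone 8: key C–O disconnection at C4; a one-flask dissolving-metal reduction / enolate hydroboration–oxidation converts the enone into the 3β,4α-diol and sets C3, C4 and C5.
4. 8 ⇒ ketone 1 + ethyl vinyl ketone 3: Robinson annulation through a chiral-imine Michael addition that sets C10.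
5. Ring order: ring B is bought as cyclohexanone 1; ring A is closed onto it in step 2. The dioxolane already present in 1 is the only protecting group.

Assumption: racemic 1 is taken as a catalogue compound; trivial names use eudesmane numbering (C10 angular-methyl carbon, C5 ring-fusion CH, C3 and C4 the oxygenated carbons of ring A, C8 the carbonyl and C7 the side-chain carbon of ring B, C11 the carbinol carbon of the side chain).

**Step 1**
Reactants: 1 7-methyl-1,4-dioxaspiro[4.5]decan-8-one (racemic); 2 (R)-1-phenylethan-1-amine; 3 pent-1-en-3-one (ethyl vinyl ketone)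
Product: 6 (7R)-7-methyl-7-(3-oxopentyl)-1,4-dioxaspiro[4.5]decan-8-one, via ketimine 4 (not isolated), via Michael adduct imine 5 (not isolated)
Conditions: 2 (1.05 equiv), toluene, reflux, Dean–Stark; then 3 (1.3 equiv), THF, 40 °C, 72 h; then 10% aq AcOH, 20 °C, 1 h
Reagents that add atoms: pent-1-en-3-one 3 (C=CC(=O)CC); water (O)
Why: d'Angelo-type asymmetric Michael addition (aza-ene reaction of the more substituted secondary enamine tautomer of imine 4), in which the enone is delivered to the methyl-bearing carbon on the face anti to the phenyl group of the (R)-auxiliary through a chair-like transition state with internal N–H transfer, setting C10 as R (10β-methyl, typically about 90% ee) before mild hydrolysis releases the auxiliary and leaves the dioxolane intact.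

**Step 2**
Reactants: 6 (7R)-7-methyl-7-(3-oxopentyl)-1,4-dioxaspiro[4.5]decan-8-one
Product: 8 (10R)-8,8-ethylenedioxy-11,12,13-trinoreudesm-4-en-3-one, via ketol 7 (not isolated)
Conditions: NaOMe (1.0 equiv), MeOH, 60 °C
Reagents that add atoms: none
Why: Intramolecular aldol condensation (second stage of the Robinson annulation), in which the ethyl-ketone α-carbon C4 adds to the ring carbonyl C5 and E1cB dehydration of ketol 7 gives the conjugated 4-methyl-Δ4-3-ketone, creating no stereocentre and leaving C10 untouched.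

**Step 3**
Reactants: 8 (10R)-8,8-ethylenedioxy-11,12,13-trinoreudesm-4-en-3-one
Product: 12 (4aR,5S,6S,8aR)-5,6-dihydroxy-5,8a-dimethyloctahydronaphthalen-2(1H)-one (3β,4α-dihydroxy-11,12,13-trinor-5α-eudesman-8-one), via enolate 9 (not isolated), via boryl alkoxide 10 (not isolated), via diol ketal 11 (not isolated)
Conditions: Li (2.1 equiv), t-BuOH (1.0 equiv), NH3(l)/THF, −78 → −33 °C; evaporate NH3, THF; BH3·THF (5 equiv), 0 → 40 °C; then 3 M NaOH, 30% H2O2, 0 → 20 °C; then 2 M HCl, THF, 20 °C
Reagents that add atoms: hydrogen peroxide (OO); water (O)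
Why: Proposed new method: a one-flask dissolving-metal enone reduction / enolate hydroboration–oxidation, in which Li/NH3 sets the trans ring fusion (axial protonation at C5, 5α-H) and leaves only the C3–C4 lithium enolate 9, whose nucleophilic C4 takes up BH3 on the α-face anti to the axial C10 methyl with hydride delivered to C3 on the same face (syn addition), the resulting trans-diequatorial β-boryl alkoxide 10 being unable to reach the syn- or anti-periplanar geometry needed for B–O elimination in the locked trans-decalin, so that stereoretentive B-to-O oxidation gives the 4α-hydroxyl and the 3β-ol and the acid finish unmasks the C8 ketone; the closest known reactions are Stork-type reductive enolate trapping and the hydroboration–oxidation of preformed silyl enol ethers to trans-1,2-diol derivatives.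

**Step 4**
Reactants: 12 (4aR,5S,6S,8aR)-5,6-dihydroxy-5,8a-dimethyloctahydronaphthalen-2(1H)-one; 13 acetone
Product: 15 3β,4α,11-trihydroxy-5α-eudesman-8-one (C7 epimers), via enolate 14 (not isolated)
Conditions: LiN(iPr)2 (3.3 equiv), THF, −78 °C, 1 h; 13 (5 equiv), −78 °C, 15 min; AcOH, −78 °C
Reagents that add atoms: acetone 13 (CC(C)=O)
Why: Kinetic lithium-enolate aldol addition, in which the two hydroxyls are deprotonated first, the third equivalent of base removes the unhindered C7 proton (C9 is neopentylic next to the quaternary C10) and the enolate adds to acetone, the new C7 centre being irrelevant because it becomes sp2 in the next steps.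

**Step 5**
Reactants: 15 3β,4α,11-trihydroxy-5α-eudesman-8-one (C7 epimers)
Product: 16 (4aR,5S,6S,8aR)-5,6-dihydroxy-5,8a-dimethyl-3-(propan-2-ylidene)octahydronaphthalen-2(1H)-one (3β,4α-dihydroxy-5α-eudesm-7(11)-en-8-one)
Conditions: p-TsOH·H2O (10 mol %), toluene, 50 °C
Reagents that add atoms: none
Why: Acid-catalysed dehydration of a tertiary β-hydroxy ketone through its enol (completion of the aldol condensation) gives the conjugated isopropylidene ketone, while the C4 tertiary carbinol is spared because ionisation there is disfavoured by the adjacent C3 oxygen; no stereocentre is touched.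

**Step 6**
Reactants: 16 3β,4α-dihydroxy-5α-eudesm-7(11)-en-8-one
Product: 18 (4aR,5S,6S,8aR)-5,6-dihydroxy-3-(2-hydroxypropan-2-yl)-5,8a-dimethyl-4a,5,6,7,8,8a-hexahydronaphthalen-2(1H)-one (3β,4α,11-trihydroxy-5α-eudesm-6-en-8-one), via hydroperoxide 17 (not isolated)
Conditions: O2, 5,10,15,20-tetraphenylporphyrin (1 mol %), CH2Cl2/MeOH 9:1, white LEDs, 0 °C; then PPh3 (1.2 equiv), 0 → 20 °C
Reagents that add atoms: dioxygen (O=O)
Why: Schenck ene reaction of singlet oxygen with an s-cis α,β-unsaturated ketone, in which hydrogen is abstracted from the ring CH2 geminal to the carbonyl (C6, gem effect) while oxygen bonds to C11 and the alkene shifts into conjugation at C6=C7, PPh3 then reducing hydroperoxide 17 to the tertiary alcohol; C11 is not stereogenic and C5 is untouched.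

**Step 7**
Reactants: 18 3β,4α,11-trihydroxy-5α-eudesm-6-en-8-one; 19 angelic acid ((2Z)-2-methylbut-2-enoic acid)
Product: 21 (1S,2S,4aR,8aR)-1-hydroxy-7-(2-hydroxypropan-2-yl)-1,4a-dimethyl-6-oxo-1,2,3,4,4a,5,6,8a-octahydronaphthalen-2-yl (2Z)-2-methylbut-2-enoate (target), via mixed anhydride 20 (not isolated)
Conditions: 19 (3 equiv), 2,4,6-trichlorobenzoyl chloride (3 equiv), Et3N (6 equiv), toluene, 20 °C, 2 h; then 18, 75 °C, 24 h
Reagents that add atoms: angelic acid 19 (C/C=C(/C)C(=O)O)
Why: Yamaguchi-type mixed-anhydride esterification without nucleophilic catalyst acylates only the secondary equatorial 3β-hydroxyl (the other two are tertiary) at the less hindered angeloyl carbonyl, and the DMAP-free conditions avoid Z-to-E isomerisation, so C3 keeps its configuration and the Z alkene is retained.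

**Compound list**
1 | 7-methyl-1,4-dioxaspiro[4.5]decan-8-one (racemic) | CC1CC2(CCC1=O)OCCO2 | starting material
2 | (R)-1-phenylethan-1-amine | C[C@@H](N)c1ccccc1 | starting material (auxiliary)
3 | pent-1-en-3-one (ethyl vinyl ketone) | C=CC(=O)CC | starting material
4 | 7-methyl-N-[(1R)-1-phenylethyl]-1,4-dioxaspiro[4.5]decan-8-imine | CC1CC2(OCCO2)CCC1=N[C@H](C)c1ccccc1 | intermediate (not isolated)
5 | (7R)-7-methyl-7-(3-oxopentyl)-N-[(1R)-1-phenylethyl]-1,4-dioxaspiro[4.5]decan-8-imine | CCC(=O)CC[C@]1(C)CC2(OCCO2)CCC1=N[C@H](C)c1ccccc1 | intermediate (not isolated)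
6 | (7R)-7-methyl-7-(3-oxopentyl)-1,4-dioxaspiro[4.5]decan-8-one | CCC(=O)CC[C@]1(C)CC2(OCCO2)CCC1=O | intermediate
7 | (10R)-8,8-ethylenedioxy-5-hydroxy-11,12,13-trinoreudesman-3-one (ketol, C4 and C5 not controlled) | O=C1CC[C@]2(C)CC3(OCCO3)CCC2(O)C1C | intermediate (not isolated)
8 | (10R)-8,8-ethylenedioxy-11,12,13-trinoreudesm-4-en-3-one | O=C1CC[C@]2(C)CC3(OCCO3)CCC2=C1C | intermediate
9 | lithium 8,8-ethylenedioxy-11,12,13-trinor-5α-eudesm-3-en-3-olate | [Li+].[O-]C1=C(C)[C@@H]2CCC3(OCCO3)C[C@@]2(C)CC1 | intermediate (not isolated)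
10 | lithium 4α-boranyl-8,8-ethylenedioxy-11,12,13-trinor-5α-eudesman-3β-olate | [Li+].[O-][C@H]1CC[C@]2(C)CC3(OCCO3)CC[C@H]2[C@]1(C)B | intermediate (not isolated)
11 | 8,8-ethylenedioxy-11,12,13-trinor-5α-eudesmane-3β,4α-diol | O[C@H]1CC[C@]2(C)CC3(OCCO3)CC[C@H]2[C@]1(C)O | intermediate (not isolated)
12 | (4aR,5S,6S,8aR)-5,6-dihydroxy-5,8a-dimethyloctahydronaphthalen-2(1H)-one | O[C@H]1CC[C@]2(C)CC(=O)CC[C@H]2[C@]1(C)O | intermediate
13 | acetone | CC(C)=O | starting material
14 | trilithium 3β,4α-dioxido-11,12,13-trinor-5α-eudesm-7-en-8-olate | [Li+].[Li+].[Li+].[O-][C@H]1CC[C@]2(C)CC([O-])=CC[C@H]2[C@]1(C)[O-] | intermediate (not isolated)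
15 | 3β,4α,11-trihydroxy-5α-eudesman-8-one (C7 epimers) | O[C@H]1CC[C@]2(C)CC(=O)C(C(C)(C)O)C[C@H]2[C@]1(C)O | intermediate
16 | 3β,4α-dihydroxy-5α-eudesm-7(11)-en-8-one | O[C@H]1CC[C@]2(C)CC(=O)C(=C(C)C)C[C@H]2[C@]1(C)O | intermediate
17 | 11-hydroperoxy-3β,4α-dihydroxy-5α-eudesm-6-en-8-one | O[C@H]1CC[C@]2(C)CC(=O)C(C(C)(C)OO)=C[C@H]2[C@]1(C)O | intermediate (not isolated)
18 | 3β,4α,11-trihydroxy-5α-eudesm-6-en-8-one | O[C@H]1CC[C@]2(C)CC(=O)C(C(C)(C)O)=C[C@H]2[C@]1(C)O | intermediate
19 | angelic acid, (2Z)-2-methylbut-2-enoic acid | C/C=C(/C)C(=O)O | starting material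
20 | (2Z)-2-methylbut-2-enoic 2,4,6-trichlorobenzoic anhydride | C/C=C(/C)C(=O)OC(=O)c1c(Cl)cc(Cl)cc1Cl | intermediate (not isolated)
21 | 3β-angeloyloxy-4α,11-dihydroxy-5α-eudesm-6-en-8-one (CNP0261892.1) | C/C=C(/C)C(=O)O[C@H]1CC[C@]2(C)CC(=O)C(C(C)(C)O)=C[C@H]2[C@]1(C)O | target

**Totals and risks**
Total step count: 7. Longest linear sequence: 7 steps (1 → 6 → 8 → 12 → 15 → 16 → 18 → 21).

The three steps most likely to fail are steps 3, 6 and 7.

Step 3 (the proposed new step) may stop at an unreactive O-borylated enolate or lose boron and oxygen to give an alkene. The fallback uses known chemistry, sets out from 8 and comes back at 12. The same Li/NH3 reduction gives enolate 9, which is trapped with Me3SiCl/Et3N as the isolated 8,8-ethylenedioxy-3-(trimethylsilyloxy)-11,12,13-trinor-5α-eudesm-3-ene F1. Rubottom oxidation (mCPBA, NaHCO3, CH2Cl2, −20 °C) epoxidises the α-face and silyl migration gives 8,8-ethylenedioxy-4α-(trimethylsilyloxy)-11,12,13-trinor-5α-eudesman-3-one F2. NaBH4 (MeOH, 0 °C) delivers hydride axially to give 8,8-ethylenedioxy-4α-(trimethylsilyloxy)-11,12,13-trinor-5α-eudesman-3β-ol F3. 2 M HCl in THF then removes the silyl ether and the dioxolane to give 12.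

Step 6 may give the wrong ene regiochemistry (methyl hydrogen abstraction) or react sluggishly. The fallback sets out from 12 and comes back at 18, replacing steps 4 to 6 by a seleno-aldol sequence. Enolate 14 (LiN(iPr)2, 3.3 equiv, THF, −78 °C) is selenenylated with PhSeCl to give 3β,4α-dihydroxy-7-(phenylselanyl)-11,12,13-trinor-5α-eudesman-8-one F4. A second deprotonation at the selenium-bearing C7 and addition to acetone 13 gives 3β,4α,11-trihydroxy-7-(phenylselanyl)-5α-eudesman-8-one F5. H2O2/pyridine (CH2Cl2, 0 °C) gives the selenoxide of that aldol F6, whose syn-elimination can only use the C6 hydrogens and delivers 18.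

Step 7 may suffer Z-to-E isomerisation to the tiglate or slow acylation of the hindered 3β-hydroxyl. The fallback sets out from 18 and comes back at 21, building the Z alkene after the ester bond is made. Steglich esterification (DCC, DMAP, CH2Cl2) with 2-[bis(2,2,2-trifluoroethoxy)phosphoryl]propanoic acid gives 3β-{2-[bis(2,2,2-trifluoroethoxy)phosphoryl]propanoyloxy}-4α,11-dihydroxy-5α-eudesm-6-en-8-one F7. Z-selective Still–Gennari olefination (KN(SiMe3)2, 18-crown-6, THF, −78 °C, acetaldehyde) then gives 21.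

**Further compounds**
F1 | step 3 | 8,8-ethylenedioxy-3-(trimethylsilyloxy)-11,12,13-trinor-5α-eudesm-3-ene | C[Si](C)(C)OC1=C(C)[C@@H]2CCC3(OCCO3)C[C@@]2(C)CC1
F2 | step 3 | 8,8-ethylenedioxy-4α-(trimethylsilyloxy)-11,12,13-trinor-5α-eudesman-3-one | O=C1CC[C@]2(C)CC3(OCCO3)CC[C@H]2[C@]1(C)O[Si](C)(C)C
F3 | step 3 | 8,8-ethylenedioxy-4α-(trimethylsilyloxy)-11,12,13-trinor-5α-eudesman-3β-ol | O[C@H]1CC[C@]2(C)CC3(OCCO3)CC[C@H]2[C@]1(C)O[Si](C)(C)C
F4 | step 6 | 3β,4α-dihydroxy-7-(phenylselanyl)-11,12,13-trinor-5α-eudesman-8-one (C7 epimers) | O[C@H]1CC[C@]2(C)CC(=O)C([Se]c3ccccc3)C[C@H]2[C@]1(C)O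
F5 | step 6 | 3β,4α,11-trihydroxy-7-(phenylselanyl)-5α-eudesman-8-one | O[C@H]1CC[C@]2(C)CC(=O)C([Se]c3ccccc3)(C(C)(C)O)C[C@H]2[C@]1(C)O
F6 | step 6 | 3β,4α,11-trihydroxy-7-(phenylseleninyl)-5α-eudesman-8-one (selenoxide) | O[C@H]1CC[C@]2(C)CC(=O)C([Se](=O)c3ccccc3)(C(C)(C)O)C[C@H]2[C@]1(C)O
F7 | step 7 | 3β-{2-[bis(2,2,2-trifluoroethoxy)phosphoryl]propanoyloxy}-4α,11-dihydroxy-5α-eudesm-6-en-8-one | CC(C(=O)O[C@H]1CC[C@]2(C)CC(=O)C(C(C)(C)O)=C[C@H]2[C@]1(C)O)P(=O)(OCC(F)(F)F)OCC(F)(F)F
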